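If you take over the delta flask, it holds 480 mM of substrate, 480 mM of partner and 3.60 mM of free catalyst, and we owe a figure for its product at 7.9 h.

| setting | beta | alpha | zeta | delta |
|---|---|---|---|---|
| substrate | 120 mM | 60.0 mM | 120 mM | 480 mM |
| partner | 120 mM | 120 mM | 120 mM | 480 mM |
| free catalyst | 3.60 mM | 3.60 mM | 7.20 mM | 3.60 mM |
| time |  |  |  | 7.9 h |

| run | time / h | [product] / mM |
|---|---|---|
| beta run | 0.32 | 11.4 |
| beta run | 0.60 | 19.0 |
| beta run | 1.1 | 30.7 |
| beta run | 2.2 | 40.8 |
| beta run | 4.1 | 52.0 |
| beta run | 7.9 | 61.4 |
| alpha run | 0.32 | 9.1 |
| alpha run | 0.60 | 16.4 |
| alpha run | 1.1 | 24.3 |
| alpha run | 2.2 | 36.3 |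
| alpha run | 4.1 | 47.7 |
| alpha run | 7.9 | 55.2 |
| zeta run | 0.32 | 21.1 |
| zeta run | 0.60 | 34.3 |
| zeta run | 1.1 | 49.6 |
| zeta run | 2.2 | 67.8 |
| zeta run | 4.1 | 78.9 |
| zeta run | 7.9 | 78.7 |

(each reading ± 1 mM)

- Overall: substrate + partner -> product, with free catalyst as catalyst.
- Constant volume, constant temperature.
- "The second partner" is partner.
- An order is taken over about fifteen percent of the charge, up and down.

1. the exponent of [free catalyst] in the starting rate at the charge of the beta run (at the point where two percent of the substrate have become product)
2. the exponent of [substrate] in the starting rate at the charge of the beta run (at the point where two percent of the substrate have become product) (one fixed amount of product, the same in the runs compared)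
3. product in the delta run at 7.9 h, as a share of the substrate charged
4. which of these the readings show (nothing beyond the main steps / the second partner is lost in pairs / the catalyst rests as a dimer / an uncatalysed path runs beside / the substrate is lost by itself)

Start with the zeta run. Its product stands at 0.657 of the charge from 4.1 h on, although a share of 0.343 of its substrate has not become product. The alpha run, with the same partner charge, reaches 0.920 of its substrate. We therefore read the partner as the limiting reagent of zeta, going two ways: into product at a rate that follows the partner, and lost in pairs at a rate that follows its square.

Call the crossing x the share of the partner charge at which these two rates are level. Above it pairing takes more partner, and below it product-making does. Treating the product-making constant as steady, our reckoning is: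

end share of the partner charge = x · ln(1 + 1/x)

Trying x = 0.833 in this line gives an end share of 0.657, level with the share read from zeta, so we take this as zeta's crossing. The crossing follows the catalyst, so the beta run has

x = 0.833 × 3.60 mM / 7.20 mM = 0.417

This beta crossing keeps its partner level when the charge changes. Delta has the catalyst of beta, so on its larger charge

x = 0.104, end share = 24.6%

Delta charges partner and substrate equally, so this is also the share of its substrate. Do not change its free catalyst, since the crossing is tied to it.

The forecast gives 0.95 and 0.3 for the orders, 31% for delta, which is higher than our figure, and "the second partner is lost in pairs". In its words: “The partner must be dying, and faster when concentrated”.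

The flask gives orders of 1.0 and 0.21, 25.7% for delta, and "the second partner is lost in pairs".

    free catalyst + substrate → loaded catalyst + by-product (547.2 M⁻¹ h⁻¹)
    loaded catalyst + partner → product + free catalyst (117.0 M⁻¹ h⁻¹)
    2 partner → lost reagent (3.456 M⁻¹ h⁻¹)

The delta run proves the reason: the loss of partner in pairs accounts for 91% of what is missing from delta's product, and with that step taken away the run gives 93.4% instead of 25.7%. Delta starts at 9.62 crossings, higher than the 2.40 of the beta run. On beta, the same crossing gives an end share of 0.510 of the charge, and the last beta reading stands at 0.512.

The earlier runs and the new flask stem from a simulated flask from invented constants.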